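**Plan**
1. Numbering used throughout: C1–C2–C3 (five-membered ring), C3a (carbinol carbon), C4–C8 (seven-membered ring), C8a (quaternary carbon). The target is read as (3R,3aS,8S,8aR): a cis-fused hydroazulene with 8a-CH3, 3a-OH, 3-isopropyl and 8-acyloxy all on one face.
2. Retrosynthetic cuts, in order: ester C8–O acyl bond; C6–CH3 (with the C6=C7 unsaturation); one isopropyl C–C (the isopropyl carbon is a latent acetyl carbonyl); C3–C3a (aldol, closes the five-membered ring); C2=C3 (cross-metathesis); C8a–C1 and C8a–CH3 (alkylations of a 1,3-dione).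
3. Forward: the seven-membered ring is bought as cycloheptane-1,3-dione; C8a is alkylated twice and the chain is extended by metathesis; the five-membered ring is closed in step 4; the seven-membered ring is then dressed (C6 methyl, C6=C7, C8 carbinol, ester).
4. Stereochemistry: C8a, C3a and C3 arise together in step 4 (ligand-controlled choice between two enantiotopic carbonyls, cis ring fusion, syn aldol); C8 is set in step 9 by catalyst-controlled reduction.
5. Enabling feature: C8a lies between the two oxygen-bearing carbons C3a and C8, so the seven-membered ring is a latent, prochiral 2,2-disubstituted cycloheptane-1,3-dione; C3, three bonds from C8a, carries the isopropyl carbon and is therefore the α-carbon of a latent methyl ketone enolate.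

Key step: step 4

Remark: the ligand enantiomer in step 4 cannot be predicted with confidence and would be fixed in a pilot run (the route is written for the one that gives 9); the catalyst enantiomer in step 9 follows the usual large/small model.

**Step 1**
Reactants: 1 cycloheptane-1,3-dione; 2 iodomethane
Product: 3 2-methylcycloheptane-1,3-dione
Conditions: MeI (0.95 equiv), K2CO3, acetone, reflux
Reagents that add atoms: iodomethane (2), CI
Why: C-alkylation of a β-diketone enolate; the seven-membered 1,3-dione is mainly in the diketo form and should alkylate at carbon like pentane-2,4-dione, and no stereocentre is formed.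

**Step 2**
Reactants: 3 2-methylcycloheptane-1,3-dione; 4 allyl methyl carbonate
Product: 5 2-methyl-2-(prop-2-en-1-yl)cycloheptane-1,3-dione
Conditions: Pd(PPh3)4 (2 mol %), THF, rt
Reagents that add atoms: allyl methyl carbonate (4), C=CCOC(=O)OC
Why: Tsuji–Trost allylation; zerovalent palladium ionises the carbonate to a π-allyl complex and methoxide (after loss of CO2), and the soft dione enolate attacks through carbon to give the quaternary, still prochiral C8a.

**Step 3**
Reactants: 5 2-methyl-2-(prop-2-en-1-yl)cycloheptane-1,3-dione; 6 but-3-en-2-one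
Product: 7 2-methyl-2-[(2E)-4-oxopent-2-en-1-yl]cycloheptane-1,3-dione
Conditions: second-generation Grubbs catalyst (H2IMes)(PCy3)Cl2Ru=CHPh (5 mol %), but-3-en-2-one (3 equiv), CH2Cl2, 40 °C
Reagents that add atoms: but-3-en-2-one (6), CC(=O)C=C
Why: Olefin cross-metathesis of a terminal alkene with an electron-poor vinyl ketone, which should give the cross product as the E-enone with loss of ethene.

**Step 4**
Reactants: 7 2-methyl-2-[(2E)-4-oxopent-2-en-1-yl]cycloheptane-1,3-dione
Product: 9 (3S,3aS,8aS)-3-acetyl-3a-hydroxy-8a-methyl-2,3,3a,4,5,6,7,8a-octahydroazulen-8(1H)-one, via silyl ether 8 (not isolated)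
Conditions: Cu(OAc)2·H2O (5 mol %), (R)- or (S)-DTBM-SEGPHOS (5.5 mol %, the enantiomer that gives 9), (EtO)2MeSiH (1.5 equiv), toluene, −25 °C; then aq. NH4F
Reagents that add atoms: none
Why: The phosphine-ligated monovalent copper hydride adds hydride to C2 of the E-enone (1,4-reduction), and the resulting Z copper enolate adds through C3 to one ring carbonyl (C3a); the silane silylates the copper aldolate to 8 and regenerates copper hydride. The closest known reaction type is the copper-hydride-catalysed reductive aldol cyclisation of enone-tethered 2,2-disubstituted cyclic 1,3-diones, including desymmetrising variants with chiral bisphosphines on the five- and six-membered diones. The five-membered ring closes in the 5-(enolexo)-exo-trig mode. C8a becomes stereogenic only through the choice between the two enantiotopic carbonyl groups, which the chiral bisphosphine on copper makes; C3a follows from C8a because the three-atom tether can reach the carbonyl only from its own face, which gives the cis ring fusion with OH and CH3 on one side; C3 is set by the closed, copper-bridged Zimmerman–Traxler-type transition state of the Z enolate, which places acetyl cis to the new hydroxyl. The step needs 1,4- over 1,2-hydride delivery and ring closure faster than silyl transfer to the enolate; the soft ligated hydride should prefer the β-monosubstituted enone over the ketone carbonyls, and the aldol is intramolecular onto an inductively activated dione carbonyl at low temperature.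

**Step 5**
Reactants: 9 (3S,3aS,8aS)-3-acetyl-3a-hydroxy-8a-methyl-2,3,3a,4,5,6,7,8a-octahydroazulen-8(1H)-one; 10 dibromomethane
Product: 11 (3R,3aS,8aS)-3a-hydroxy-8a-methyl-3-(prop-1-en-2-yl)-2,3,3a,4,5,6,7,8a-octahydroazulen-8(1H)-one
Conditions: Zn, CH2Br2, TiCl4 (pre-formed reagent, 1.5 equiv), THF/CH2Cl2, 0 °C to rt
Reagents that add atoms: dibromomethane (10), BrCBr
Why: Lombardo–Takai methylenation; the non-basic zinc–titanium methylene reagent should olefinate the methyl ketone without enolising C3 or opening the aldol, and should leave the C8 carbonyl, which is buried next to the quaternary C8a.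

**Step 6**
Reactants: 11 (3R,3aS,8aS)-3a-hydroxy-8a-methyl-3-(prop-1-en-2-yl)-2,3,3a,4,5,6,7,8a-octahydroazulen-8(1H)-one
Product: 12 (3R,3aS,8aS)-3a-hydroxy-8a-methyl-3-(propan-2-yl)-2,3,3a,4,5,6,7,8a-octahydroazulen-8(1H)-one
Conditions: H2 (3 atm), RhCl(PPh3)3 (10 mol %), toluene/EtOH, rt
Reagents that add atoms: none
Why: Homogeneous hydrogenation of a 1,1-disubstituted alkene with RhCl(PPh3)3, which does not migrate the double bond toward C3, so the C3 configuration from step 4 should be kept.

**Step 7**
Reactants: 12 (3R,3aS,8aS)-3a-hydroxy-8a-methyl-3-(propan-2-yl)-2,3,3a,4,5,6,7,8a-octahydroazulen-8(1H)-one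
Product: 14 (3R,3aS,8aS)-8a-methyl-3-(propan-2-yl)-3a-[(trimethylsilyl)oxy]-2,3,3a,4,5,8a-hexahydroazulen-8(1H)-one, via bis-silyl compound 13 (not isolated)
Conditions: TMSOTf (2.5 equiv), Et3N, CH2Cl2, 0 °C; then Pd(OAc)2 (1.1 equiv), MeCN, rt
Reagents that add atoms: trimethylsilyl trifluoromethanesulfonate, C[Si](C)(C)OS(=O)(=O)C(F)(F)F
Why: Soft enolisation silylates the tertiary alcohol and turns the C8 ketone (enolisable only toward C7) into its silyl enol ether, and Saegusa–Ito oxidation (α-palladation, β-hydride elimination from C6) then gives the C6–C7 enone; the silyl ether on O3a stays as protection against retro-aldol opening in step 8.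

**Step 8**
Reactants: 14 (3R,3aS,8aS)-8a-methyl-3-(propan-2-yl)-3a-[(trimethylsilyl)oxy]-2,3,3a,4,5,8a-hexahydroazulen-8(1H)-one; 15 methyllithium
Product: 17 (3R,3aS,8aS)-6,8a-dimethyl-3-(propan-2-yl)-3a-[(trimethylsilyl)oxy]-2,3,3a,4,5,8a-hexahydroazulen-8(1H)-one, via silyl enol ether 16 (not isolated)
Conditions: MeLi, CuI, Et2O/THF, −78 °C (gives Me2CuLi), TMSCl; then Pd(OAc)2 (1.1 equiv), MeCN, rt
Reagents that add atoms: lithium dimethylcuprate, [Li+].C[Cu-]C (made in the flask from methyllithium 15, [Li]C, and CuI)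
Why: Conjugate addition of the cuprate (accelerated by TMSCl) puts the methyl group on C6 and traps the enolate as silyl enol ether 16, and a second Saegusa–Ito oxidation restores the C6–C7 double bond and erases the transient C6 stereocentre.

**Step 9**
Reactants: 17 (3R,3aS,8aS)-6,8a-dimethyl-3-(propan-2-yl)-3a-[(trimethylsilyl)oxy]-2,3,3a,4,5,8a-hexahydroazulen-8(1H)-one
Product: 19 (3R,3aS,8S,8aR)-6,8a-dimethyl-3-(propan-2-yl)-2,3,4,5,8,8a-hexahydroazulene-3a,8(1H)-diol, via silylated alcohol 18 (not isolated)
Conditions: (R)-2-methyl-CBS-oxazaborolidine (20 mol %), catecholborane, toluene, −78 °C; then TBAF, THF, 0 °C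
Reagents that add atoms: none
Why: Corey–Bakshi–Shibata reduction; the oxazaborolidine should bind the carbonyl oxygen anti to the large quaternary C8a and deliver hydride 1,2 to the face opposite the angular methyl, giving the 8S allylic alcohol cis to O3a under reagent control, after which fluoride frees the tertiary hydroxyl.

**Step 10**
Reactants: 19 (3R,3aS,8S,8aR)-6,8a-dimethyl-3-(propan-2-yl)-2,3,4,5,8,8a-hexahydroazulene-3a,8(1H)-diol; 20 4-methoxybenzoyl chloride
Product: 21 (3R,3aS,8S,8aR)-3a-hydroxy-6,8a-dimethyl-3-(propan-2-yl)-1,2,3,3a,4,5,8,8a-octahydroazulen-8-yl 4-methoxybenzoate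
Conditions: 4-methoxybenzoyl chloride (1.2 equiv), DMAP, Et3N, CH2Cl2, rt
Reagents that add atoms: 4-methoxybenzoyl chloride (20), COc1ccc(cc1)C(Cl)=O
Why: DMAP-catalysed acylation through the acylpyridinium ion should esterify only the secondary allylic alcohol, because the tertiary C3a hydroxyl sits between a quaternary carbon and a branched methine.

**Compound list**
1 | cycloheptane-1,3-dione | O=C1CCCCC(=O)C1 | starting material
2 | iodomethane | CI | starting material
3 | 2-methylcycloheptane-1,3-dione | CC1C(=O)CCCCC1=O | intermediate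
4 | allyl methyl carbonate | C=CCOC(=O)OC | starting material
5 | 2-methyl-2-(prop-2-en-1-yl)cycloheptane-1,3-dione | C=CCC1(C)C(=O)CCCCC1=O | intermediate
6 | but-3-en-2-one | CC(=O)C=C | starting material
7 | 2-methyl-2-[(2E)-4-oxopent-2-en-1-yl]cycloheptane-1,3-dione | CC(=O)/C=C/CC1(C)C(=O)CCCCC1=O | intermediate
8 | (3S,3aS,8aS)-3-acetyl-3a-{[diethoxy(methyl)silyl]oxy}-8a-methyl-2,3,3a,4,5,6,7,8a-octahydroazulen-8(1H)-one | O=C1CCCC[C@]2(O[Si](C)(OCC)OCC)[C@@H](C(C)=O)CC[C@]12C | intermediate (not isolated)
9 | (3S,3aS,8aS)-3-acetyl-3a-hydroxy-8a-methyl-2,3,3a,4,5,6,7,8a-octahydroazulen-8(1H)-one | O=C1CCCC[C@]2(O)[C@@H](C(C)=O)CC[C@]12C | intermediate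
10 | dibromomethane | BrCBr | starting material
11 | (3R,3aS,8aS)-3a-hydroxy-8a-methyl-3-(prop-1-en-2-yl)-2,3,3a,4,5,6,7,8a-octahydroazulen-8(1H)-one | O=C1CCCC[C@]2(O)[C@@H](C(C)=C)CC[C@]12C | intermediate
12 | (3R,3aS,8aS)-3a-hydroxy-8a-methyl-3-(propan-2-yl)-2,3,3a,4,5,6,7,8a-octahydroazulen-8(1H)-one | O=C1CCCC[C@]2(O)[C@@H](C(C)C)CC[C@]12C | intermediate
13 | (3R,3aS,8aR)-8a-methyl-3-(propan-2-yl)-3a,8-bis[(trimethylsilyl)oxy]-1,2,3,3a,4,5,6,8a-octahydroazulene | C[Si](C)(C)OC1=CCCC[C@]2(O[Si](C)(C)C)[C@@H](C(C)C)CC[C@]12C | intermediate (not isolated)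
14 | (3R,3aS,8aS)-8a-methyl-3-(propan-2-yl)-3a-[(trimethylsilyl)oxy]-2,3,3a,4,5,8a-hexahydroazulen-8(1H)-one | O=C1C=CCC[C@]2(O[Si](C)(C)C)[C@@H](C(C)C)CC[C@]12C | intermediate
15 | methyllithium | [Li]C | starting material
16 | (3R,3aS,8aR)-6,8a-dimethyl-3-(propan-2-yl)-3a,8-bis[(trimethylsilyl)oxy]-1,2,3,3a,4,5,6,8a-octahydroazulene, both C6 epimers | C[Si](C)(C)OC1=CC(C)CC[C@]2(O[Si](C)(C)C)[C@@H](C(C)C)CC[C@]12C | intermediate (not isolated)
17 | (3R,3aS,8aS)-6,8a-dimethyl-3-(propan-2-yl)-3a-[(trimethylsilyl)oxy]-2,3,3a,4,5,8a-hexahydroazulen-8(1H)-one | O=C1C=C(C)CC[C@]2(O[Si](C)(C)C)[C@@H](C(C)C)CC[C@]12C | intermediate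
18 | (3R,3aS,8S,8aR)-6,8a-dimethyl-3-(propan-2-yl)-3a-[(trimethylsilyl)oxy]-1,2,3,3a,4,5,8,8a-octahydroazulen-8-ol | O[C@H]1C=C(C)CC[C@]2(O[Si](C)(C)C)[C@@H](C(C)C)CC[C@]12C | intermediate (not isolated)
19 | (3R,3aS,8S,8aR)-6,8a-dimethyl-3-(propan-2-yl)-2,3,4,5,8,8a-hexahydroazulene-3a,8(1H)-diol | O[C@H]1C=C(C)CC[C@]2(O)[C@@H](C(C)C)CC[C@]12C | intermediate
20 | 4-methoxybenzoyl chloride | COc1ccc(cc1)C(Cl)=O | starting material
21 | (3R,3aS,8S,8aR)-3a-hydroxy-6,8a-dimethyl-3-(propan-2-yl)-1,2,3,3a,4,5,8,8a-octahydroazulen-8-yl 4-methoxybenzoate | COc1ccc(C(=O)O[C@H]2C=C(C)CC[C@]3(O)[C@@H](C(C)C)CC[C@]23C)cc1 | target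

**Step count**
Total steps: 10. Longest linear sequence: 10 (from cycloheptane-1,3-dione).

**Steps most likely to fail**

Step 4. The chiral copper enolate may discriminate poorly between the two enantiotopic carbonyl groups, or the enolate may be silylated before it closes the ring. The fallback sets out from 7 and comes back at 9. Stoichiometric [(Ph3P)CuH]6 in toluene (−40 °C to rt) should close the ring with the same relative configuration but without asymmetric induction, giving 9 together with its mirror image, (3R,3aR,8aR)-3-acetyl-3a-hydroxy-8a-methyl-2,3,3a,4,5,6,7,8a-octahydroazulen-8(1H)-one F1. The two enantiomers are separated by preparative chromatography on a chiral stationary phase, and 9 goes on.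

Step 5. The reagent may not discriminate fully between the two ketone groups, or the Lewis-acidic mixture may open the unprotected β-hydroxy diketone by retro-aldol cleavage. The fallback sets out from 9 and comes back at 14, at the cost of one extra step. N-(Trimethylsilyl)imidazole should give the silyl ether (3S,3aS,8aS)-3-acetyl-8a-methyl-3a-[(trimethylsilyl)oxy]-2,3,3a,4,5,6,7,8a-octahydroazulen-8(1H)-one F2. Wittig methylenation (Ph3PCH3Br, KOtBu, THF, 0 °C), which spares ketones next to a quaternary carbon, should then give (3R,3aS,8aS)-8a-methyl-3-(prop-1-en-2-yl)-3a-[(trimethylsilyl)oxy]-2,3,3a,4,5,6,7,8a-octahydroazulen-8(1H)-one F3. Hydrogenation (H2, RhCl(PPh3)3) should give (3R,3aS,8aS)-8a-methyl-3-(propan-2-yl)-3a-[(trimethylsilyl)oxy]-2,3,3a,4,5,6,7,8a-octahydroazulen-8(1H)-one F4, which under the conditions of step 7 passes through 13 to 14.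

Step 9. Facial selectivity may erode if the catalyst's preference opposes the intrinsic bias of the cis-fused bicycle, or the hindered carbonyl may bind the catalyst slowly and allow uncatalysed background reduction. The fallback sets out from 17 and comes back at 21, replacing steps 9 and 10. Dilute HCl in THF should remove the silyl group to give (3R,3aS,8aS)-3a-hydroxy-6,8a-dimethyl-3-(propan-2-yl)-2,3,3a,4,5,8a-hexahydroazulen-8(1H)-one F5. Evans–Saksena reduction (Me4NBH(OAc)3, MeCN/AcOH, −20 °C) delivers hydride intramolecularly from O3a and should deliberately give the trans diol (3R,3aS,8R,8aR)-6,8a-dimethyl-3-(propan-2-yl)-2,3,4,5,8,8a-hexahydroazulene-3a,8(1H)-diol F6. Mitsunobu esterification with 4-methoxybenzoic acid (PPh3, DIAD, toluene) should then invert C8 and install the ester, giving 21; displacement at this neopentylic allylic carbon is expected to be slow.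

**Further compounds**
F1 | step 4 | (3R,3aR,8aR)-3-acetyl-3a-hydroxy-8a-methyl-2,3,3a,4,5,6,7,8a-octahydroazulen-8(1H)-one | O=C1CCCC[C@@]2(O)[C@H](C(C)=O)CC[C@@]12C
F2 | step 5 | (3S,3aS,8aS)-3-acetyl-8a-methyl-3a-[(trimethylsilyl)oxy]-2,3,3a,4,5,6,7,8a-octahydroazulen-8(1H)-one | O=C1CCCC[C@]2(O[Si](C)(C)C)[C@@H](C(C)=O)CC[C@]12C
F3 | step 5 | (3R,3aS,8aS)-8a-methyl-3-(prop-1-en-2-yl)-3a-[(trimethylsilyl)oxy]-2,3,3a,4,5,6,7,8a-octahydroazulen-8(1H)-one | O=C1CCCC[C@]2(O[Si](C)(C)C)[C@@H](C(C)=C)CC[C@]12C
F4 | step 5 | (3R,3aS,8aS)-8a-methyl-3-(propan-2-yl)-3a-[(trimethylsilyl)oxy]-2,3,3a,4,5,6,7,8a-octahydroazulen-8(1H)-one | O=C1CCCC[C@]2(O[Si](C)(C)C)[C@@H](C(C)C)CC[C@]12C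
F5 | step 9 | (3R,3aS,8aS)-3a-hydroxy-6,8a-dimethyl-3-(propan-2-yl)-2,3,3a,4,5,8a-hexahydroazulen-8(1H)-one | O=C1C=C(C)CC[C@]2(O)[C@@H](C(C)C)CC[C@]12C
F6 | step 9 | (3R,3aS,8R,8aR)-6,8a-dimethyl-3-(propan-2-yl)-2,3,4,5,8,8a-hexahydroazulene-3a,8(1H)-diol | O[C@@H]1C=C(C)CC[C@]2(O)[C@@H](C(C)C)CC[C@]12C
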